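## Analysis of the target

The target 18 is a labdane (labdane numbering throughout): a trans-fused decalin with ring A = C1–C5, C10 (gem-dimethyl C18/C19 on C4) and ring B = C5–C10 (C7=C8 olefin, C17 on C8, angular methyl C20 on C10), carrying at C9 the chain C11–C16 that ends in a tertiary vinyl carbinol. Four of the five stereocentres lie around ring B: C5 (S), C6 (S), C9 (S) and C10 (R). H5 is α and axial, anti to the β-axial C20; the chain on C9 is β and equatorial (H9 α, anti to C20); the butanoate on C6 is α and equatorial, so H6 sits axial between the two syn-axial methyls C19 and C20. The fifth centre, C13 (R), is four bonds from the ring: it cannot be controlled from the ring nor control it, and has to be bought. Sensitive groups are the tertiary allylic alcohol at C13 (ionises and transposes with acid), the allylic C6 ester (loses across H5 to a ring B diene once activated) and the C7=C8 olefin, which has two regioisomeric positions (C8=C17, C8=C9) within reach of any cation at C8. The hardest bond is C9–C10, a quaternary carbon joined to a stereogenic methine. The hardest stereocentre is C6: C19 and C20 roof the β face, so a reagent adding to a C6 carbonyl should come from α and leave the oxygen β; the 6α oxygen is the more stable epimer but not the one reduction is expected to give. A plan must therefore settle three things together: how C9–C10 is forged with the ring antipode matched to C13, where the olefin lands, and how the C6 oxygen ends up equatorial.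

## Retrosynthetic reasoning

**18 ⇒ 17 ⇒ 16.** The O–Si bond at C13 and the acyl C–O bond at C6 are cut last. The 6α-alcohol 16 is equatorial and unhindered, so acylation is trivial, and the tertiary carbinol stays masked until nothing acidic or basic follows.

**16 ⇒ 15.** No bond is cut; the configuration at C6 is handed to thermodynamics. The ring B allylic alcohol can ionise reversibly under rhenium-oxo catalysis, and the 6α-ol is the most stable of the allylic isomers. The precursor may therefore be the C6 epimer mixture 15, and no earlier step has to control C6 kinetically.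

**15 ⇒ 14.** The C7=C8 double bond is cut by ring-closing metathesis between a vinyl carbinol on C5 and an isopropenyl group on C9. Cutting here fixes the olefin at C7=C8 by construction instead of by a choice among three β-hydrogens. The forward reaction must close a trisubstituted cyclohexene without touching the hindered C14=C15 vinyl group.

**14 ⇒ 13.** The C6–C7 bond is cut to the aldehyde 13 and a vinyl nucleophile. The facial selectivity of this addition is irrelevant because of the equilibration above.

**13 ⇒ 10 (key).** The aldehyde 13 is a 4-pentenal: C6(=O)–C5–C10–C9–C8=C7. That is the retron of an oxy-Cope rearrangement. Breaking C9–C10 and re-joining C7 to C6 gives the dienol 10, whose 1,5-diene C10=C5–C6(OH)–C7–C8=C9 consists of the six atoms of ring B. The cut is made at C9–C10 because a sigmatropic shift is the most reliable way to make a quaternary-to-tertiary bond. It also reduces C9 and C10 to one carbinol centre at C6 and two olefin geometries. The forward reaction has to pass the C6 configuration to C9 and C10 through a chair.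

**10 ⇒ 9 ⇒ 8 ⇒ 5 + 6.** The carbinol 10 comes from catalyst-controlled reduction of ketone 9, which comes from the alcohol 8. Alcohol 8 is cut at C6–C7 into β-cyclocitral 6 and the allylbarium species 7 made from chloride 5. This divides the C20 skeleton into two commercial C10 terpenes. The forward addition must go through the unsubstituted allyl terminus and keep the E olefin.

**5 ⇒ 3 ⇒ 2 ⇒ 1.** The allyl chloride comes from linalool 1 by oxidation of its E methyl group. C13 arrives with 1 and is never touched.

## Alternatives that were turned down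

**Alternative 1:** (the textbook route) Start from sclareol A1, which already holds C5, C9, C10 and C13. Dehydrate the C8 alcohol to the dienol A2, oxidise the allylic C6 methylene to the enone A3, then reduce and acylate. No skeletal bond is made. It was turned down because each remaining task runs against this scaffold. The equatorial 8α-oxygen has no anti-periplanar ring hydrogen, so elimination favours C8=C17; ionising conditions drift to C8=C9 and also ionise C13. Hydride should reach the C6 carbonyl of A3 only from the α face and give the axial 6β-alcohol A4. Inverting A4 means activating an oxygen flanked by C19 and C20 with H5 anti-periplanar, which invites diene formation. The repair of C6 would be longer than the rest of the route.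

**Alternative 2:** Biomimetic cation–olefin bicyclisation of (R)-geranyllinalool A5, forming C4–C5 and C9–C10 in one cascade and ending by proton loss to A2. It was turned down because C13 is too far from the forming bonds to choose between the two antipodal chair–chair folds, so the ring would form as both antipodes against a fixed C13. The acid would also ionise the tertiary allylic alcohol or let it trap the C8 cation as the cyclic ether A6. C6 would remain a methylene, so the route would join Alternative 1 at its weakest point.

**Alternative 3:** Close ring B directly from ketone 9: deprotonate at C7 to the 2-oxidotriene A7 and let it undergo thermal 6π-electrocyclisation, forming C9–C10 and the 7-en-6-one in one step. It was turned down for three reasons. Disrotatory closure of the accessible E olefin puts C11 and C1 cis, giving the 9-epi enone A8; the Z olefin that would give the right C9 would place an alkyl group inside, against C20, and block closure. With C6 trigonal, nothing near the forming bond is stereogenic, so both ring antipodes form. The product is again a C6 ketone, which hydride should reduce to the wrong epimer.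

Key step: step 7

Remark on the chemistry: commercial (R)-(−)-linalool is assumed to be of high enantiomeric purity; the C13 purity of every later compound rests on it.

## Route

Step 1
Reactants: 1 (R)-(−)-linalool, (3R)-3,7-dimethylocta-1,6-dien-3-ol
Product: 2 (3R)-3,7-dimethyl-3-(triethylsilyloxy)octa-1,6-diene
Conditions: Et3SiOTf, 2,6-lutidine, CH2Cl2, −78 → 0 °C
Reagents that add atoms: triethylsilyl trifluoromethanesulfonate, CC[Si](CC)(CC)OS(=O)(=O)C(F)(F)F
Why: Silyl triflate silylation of a tertiary alcohol; the ether removes the acidic proton before the organobarium and hydride-base steps and makes C13 inert to the later rhenium-oxo catalysis, which needs a free hydroxyl.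

Step 2
Reactants: 2 (3R)-3,7-dimethyl-3-(triethylsilyloxy)octa-1,6-diene
Product: 3 (2E,6R)-2,6-dimethyl-6-(triethylsilyloxy)octa-2,7-dien-1-ol
Conditions: SeO2 (cat.), t-BuOOH, salicylic acid (cat.), CH2Cl2, rt
Reagents that add atoms: selenium dioxide, O=[Se]=O (catalytic oxygen carrier); tert-butyl hydroperoxide, CC(C)(C)OO (terminal oxygen source)
Why: Riley allylic oxidation (ene reaction, then [2,3] shift) is selective for the E methyl group of a trisubstituted olefin; the vinyl group has no allylic hydrogen and should not react.

Step 3
Reactants: 3 (2E,6R)-2,6-dimethyl-6-(triethylsilyloxy)octa-2,7-dien-1-ol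
Product: 5 (2E,6R)-1-chloro-2,6-dimethyl-6-(triethylsilyloxy)octa-2,7-diene, via allylic mesylate 4 (not isolated)
Conditions: MsCl, 2,4,6-collidine, LiCl, DMF, 0 °C
Reagents that add atoms: lithium chloride, [Li+].[Cl-]
Why: In-situ mesylation and chloride displacement of a primary allylic alcohol proceed by SN2 without allylic transposition, so the E geometry is kept.

Step 4
Reactants: 5 (2E,6R)-1-chloro-2,6-dimethyl-6-(triethylsilyloxy)octa-2,7-diene; 6 β-cyclocitral, 2,6,6-trimethylcyclohex-1-ene-1-carbaldehyde
Product: 8 (1RS,3E,7R)-3,7-dimethyl-7-(triethylsilyloxy)-1-(2,6,6-trimethylcyclohex-1-en-1-yl)nona-3,8-dien-1-ol, via allylbarium chloride 7 (not isolated)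
Conditions: BaI2, lithium biphenylide (2 equiv), THF, rt; 5, −78 °C; then 6, −78 °C; aq. NH4Cl
Reagents that add atoms: none
Why: Allylbarium reagents from zerovalent barium add to carbonyl groups through the unsubstituted (α) terminus with retention of olefin geometry, which gives the linear 1,5-dien-3-ol needed for step 7; the new carbinol centre is not controlled here and is erased in step 5.

Step 5
Reactants: 8 (1RS,3E,7R)-3,7-dimethyl-7-(triethylsilyloxy)-1-(2,6,6-trimethylcyclohex-1-en-1-yl)nona-3,8-dien-1-ol
Product: 9 (3E,7R)-3,7-dimethyl-7-(triethylsilyloxy)-1-(2,6,6-trimethylcyclohex-1-en-1-yl)nona-3,8-dien-1-one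
Conditions: Dess–Martin periodinane, NaHCO3, CH2Cl2, 0 °C
Reagents that add atoms: none
Why: Buffered Dess–Martin oxidation is neutral enough to leave the β,γ-olefin out of conjugation and the silyl ether intact.

Step 6
Reactants: 9 (3E,7R)-3,7-dimethyl-7-(triethylsilyloxy)-1-(2,6,6-trimethylcyclohex-1-en-1-yl)nona-3,8-dien-1-one
Product: 10 (1S,3E,7R)-3,7-dimethyl-7-(triethylsilyloxy)-1-(2,6,6-trimethylcyclohex-1-en-1-yl)nona-3,8-dien-1-ol
Conditions: (R)-2-methyl-CBS-oxazaborolidine (20 mol %), catecholborane, toluene, −78 °C; aq. NaOH wash
Reagents that add atoms: none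
Why: Corey–Bakshi–Shibata reduction; the tetrasubstituted cyclohexenyl group is the large substituent and the allylic CH2 the small one, so the (R)-catalyst should give the (1S) carbinol (C6 of the labdane), and catecholborane is chosen because it does not hydroborate the olefins at this temperature.

Step 7
Reactants: 10 (1S,3E,7R)-3,7-dimethyl-7-(triethylsilyloxy)-1-(2,6,6-trimethylcyclohex-1-en-1-yl)nona-3,8-dien-1-ol
Product: 13 (13R)-13-(triethylsilyloxy)-6,7-secolabda-7,14-dien-6-al (5α-H; 10β-CH3; C9 as in the target), via potassium alkoxide 11 (not isolated), via potassium enolate 12 (not isolated)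
Conditions: KH, 18-crown-6, THF, 0 → 40 °C; then AcOH, THF, −78 °C → rt
Reagents that add atoms: none
Why: KH with 18-crown-6 gives the dissociated alkoxide 11, in which the oxyanion weakens the C6–C7 σ bond so that the 1,5-diene C10=C5–C6(O−)–C7–C8=C9 undergoes a charge-accelerated [3,3]-sigmatropic shift (anionic oxy-Cope rearrangement) to the enolate 12, making C9–C10 and breaking C6–C7. The closest known reaction type is the 1,2-allylation/anionic oxy-Cope sequence used as a formal conjugate allylation of β,β-disubstituted enals and enones to build quaternary carbons. No ring is closed, but the chair transition state C10–C5–C6–C7–C8–C9 is, atom for atom, the later ring B. C10 is set by the ring olefin geometry (C20 is cis to C6 and therefore axial in the chair) together with the C6 configuration: allylic 1,3-strain with C20 should force H6 inside and the alkoxide outside (pseudo-equatorial), so (6S) selects one chair and one face of C10. C9 is set by the E olefin from step 2, which puts C11 equatorial and H9 axial, anti to C20, the 9α-H/10β-methyl relation of the target. C5 is set afterwards by axial protonation of 12, which gives the equatorial aldehyde trans to the C9 branch, also the thermodynamic epimer. The step needs the [3,3] shift to outrun retro-allylation of the alkoxide and the chair to outrun the boat; the secondary alkoxide, the crown-separated ion pair at moderate temperature and the unstrained acyclic diene favour both.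

Step 8
Reactants: 13 (13R)-13-(triethylsilyloxy)-6,7-secolabda-7,14-dien-6-al
Product: 14 (6RS,13R)-6-ethenyl-13-(triethylsilyloxy)-6,7-secolabda-7,14-dien-6-ol
Conditions: CH2=CHMgBr, THF, −78 → 0 °C; aq. NH4Cl
Reagents that add atoms: vinylmagnesium bromide, C=C[Mg]Br
Why: Grignard addition to a hindered aldehyde whose α-hydrogen is shielded by two quaternary carbons, so enolisation should be slow; the inner vinyl carbon becomes C7 of the target, and both C6 epimers are acceptable because C6 is equilibrated in step 10.

Step 9
Reactants: 14 (6RS,13R)-6-ethenyl-13-(triethylsilyloxy)-6,7-secolabda-7,14-dien-6-ol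
Product: 15 (6RS,13R)-13-(triethylsilyloxy)labda-7,14-dien-6-ol
Conditions: second-generation Grubbs catalyst RuCl2(H2IMes)(PCy3)(=CHPh) (5 mol %), CH2Cl2, 40 °C
Reagents that add atoms: none
Why: Ring-closing metathesis of the allylic-alcohol vinyl group onto the isopropenyl group closes ring B as a trisubstituted cyclohexene with the olefin fixed at C7=C8; the C14=C15 vinyl group next to the fully substituted, silyloxy-bearing C13 is a poor metathesis partner and should stay out.

Step 10
Reactants: 15 (6RS,13R)-13-(triethylsilyloxy)labda-7,14-dien-6-ol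
Product: 16 (6S,13R)-13-(triethylsilyloxy)labda-7,14-dien-6-ol (6α-OH)
Conditions: Re2O7 (3 mol %), CH2Cl2, 0 °C → rt
Reagents that add atoms: none
Why: Rhenium-oxo catalysed allylic alcohol transposition under thermodynamic control: the perrhenate esters interconvert by [3,3] shifts and, because the ring B allyl cation is tertiary–secondary, by reversible ionisation, so both C6 epimers and the transposed 8-ols should funnel to the most stable isomer, the equatorial 6α-ol with the trisubstituted olefin; the silylated C13 oxygen cannot form a perrhenate and should stay untouched.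

Step 11
Reactants: 16 (6S,13R)-13-(triethylsilyloxy)labda-7,14-dien-6-ol
Product: 17 (6S,13R)-13-(triethylsilyloxy)labda-7,14-dien-6-yl butanoate
Conditions: (PrCO)2O, Et3N, DMAP (cat.), CH2Cl2, rt
Reagents that add atoms: butanoic anhydride, CCCC(=O)OC(=O)CCC
Why: DMAP-catalysed acylation of an equatorial secondary alcohol with retention at C6; no other free hydroxyl is present.

Step 12
Reactants: 17 (6S,13R)-13-(triethylsilyloxy)labda-7,14-dien-6-yl butanoate
Product: 18 (5S,6S,9S,10R,13R)-13-hydroxylabda-7,14-dien-6-yl butanoate (target)
Conditions: Bu4NF, AcOH, THF, 0 °C → rt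
Reagents that add atoms: none
Why: Buffered fluoride cleaves the triethylsilyl ether without acid (which would ionise the allylic positions) and without free alkoxide (which could attack the ester).

## Compound list

1 | (R)-(−)-linalool, (3R)-3,7-dimethylocta-1,6-dien-3-ol | C=C[C@](C)(O)CCC=C(C)C | starting material
2 | (3R)-3,7-dimethyl-3-(triethylsilyloxy)octa-1,6-diene | C=C[C@](C)(O[Si](CC)(CC)CC)CCC=C(C)C | intermediate
3 | (2E,6R)-2,6-dimethyl-6-(triethylsilyloxy)octa-2,7-dien-1-ol | C=C[C@](C)(O[Si](CC)(CC)CC)CC/C=C(\C)CO | intermediate
4 | (2E,6R)-2,6-dimethyl-6-(triethylsilyloxy)octa-2,7-dien-1-yl methanesulfonate (not isolated) | C=C[C@](C)(O[Si](CC)(CC)CC)CC/C=C(\C)COS(C)(=O)=O | intermediate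
5 | (2E,6R)-1-chloro-2,6-dimethyl-6-(triethylsilyloxy)octa-2,7-diene | C=C[C@](C)(O[Si](CC)(CC)CC)CC/C=C(\C)CCl | intermediate
6 | β-cyclocitral, 2,6,6-trimethylcyclohex-1-ene-1-carbaldehyde | CC1=C(C=O)C(C)(C)CCC1 | starting material
7 | [(2E,6R)-2,6-dimethyl-6-(triethylsilyloxy)octa-2,7-dien-1-yl]barium chloride (not isolated) | C=C[C@](C)(O[Si](CC)(CC)CC)CC/C=C(\C)C[Ba]Cl | intermediate
8 | (1RS,3E,7R)-3,7-dimethyl-7-(triethylsilyloxy)-1-(2,6,6-trimethylcyclohex-1-en-1-yl)nona-3,8-dien-1-ol (both C1 epimers) | C=C[C@](C)(O[Si](CC)(CC)CC)CC/C=C(\C)CC(O)C1=C(C)CCCC1(C)C | intermediate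
9 | (3E,7R)-3,7-dimethyl-7-(triethylsilyloxy)-1-(2,6,6-trimethylcyclohex-1-en-1-yl)nona-3,8-dien-1-one | C=C[C@](C)(O[Si](CC)(CC)CC)CC/C=C(\C)CC(=O)C1=C(C)CCCC1(C)C | intermediate
10 | (1S,3E,7R)-3,7-dimethyl-7-(triethylsilyloxy)-1-(2,6,6-trimethylcyclohex-1-en-1-yl)nona-3,8-dien-1-ol | C=C[C@](C)(O[Si](CC)(CC)CC)CC/C=C(\C)C[C@H](O)C1=C(C)CCCC1(C)C | intermediate
11 | potassium alkoxide of 10 (not isolated) | C=C[C@](C)(O[Si](CC)(CC)CC)CC/C=C(\C)C[C@H]([O-])C1=C(C)CCCC1(C)C.[K+] | intermediate
12 | potassium enolate of 13 (enolate geometry not specified; not isolated) | C=C[C@](C)(O[Si](CC)(CC)CC)CC[C@@H](C(C)=C)[C@@]1(C)CCCC(C)(C)C1=C[O-].[K+] | intermediate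
13 | (13R)-13-(triethylsilyloxy)-6,7-secolabda-7,14-dien-6-al (5α-H, 10β-CH3, C9 as in the target) | C=C[C@](C)(O[Si](CC)(CC)CC)CC[C@@H](C(C)=C)[C@@]1(C)CCCC(C)(C)[C@@H]1C=O | intermediate
14 | (6RS,13R)-6-ethenyl-13-(triethylsilyloxy)-6,7-secolabda-7,14-dien-6-ol (both C6 epimers) | C=C[C@](C)(O[Si](CC)(CC)CC)CC[C@@H](C(C)=C)[C@@]1(C)CCCC(C)(C)[C@@H]1C(O)C=C | intermediate
15 | (6RS,13R)-13-(triethylsilyloxy)labda-7,14-dien-6-ol (both C6 epimers) | C=C[C@](C)(O[Si](CC)(CC)CC)CC[C@H]1C(C)=CC(O)[C@H]2C(C)(C)CCC[C@]12C | intermediate
16 | (6S,13R)-13-(triethylsilyloxy)labda-7,14-dien-6-ol (6α-OH) | C=C[C@](C)(O[Si](CC)(CC)CC)CC[C@H]1C(C)=C[C@H](O)[C@H]2C(C)(C)CCC[C@]12C | intermediate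
17 | (6S,13R)-13-(triethylsilyloxy)labda-7,14-dien-6-yl butanoate | C=C[C@](C)(O[Si](CC)(CC)CC)CC[C@H]1C(C)=C[C@H](OC(=O)CCC)[C@H]2C(C)(C)CCC[C@]12C | intermediate
18 | (5S,6S,9S,10R,13R)-13-hydroxylabda-7,14-dien-6-yl butanoate | C=C[C@](C)(O)CC[C@H]1C(C)=C[C@H](OC(=O)CCC)[C@H]2C(C)(C)CCC[C@]12C | target

## Step count and risks

Total step count: 12. Longest linear sequence: 12 steps (1 → 18); β-cyclocitral 6 enters in step 4.

**Step 7 (key step).** The likely failures are fragmentation of the potassium alkoxide by retro-allylation (with recombination at either allyl terminus) and leakage of the C6 chirality through the chair with an axial alkoxide or through a boat. The fallback sets out from 10 and returns at 13, and removes the alkoxide altogether. The alcohol is capped as its trimethylsilyl ether F1 (Me3SiCl, imidazole) and rearranged without charge as a thermal silyloxy-Cope at about 200 °C in base-washed glass. This gives the silyl enol ether F2, which is hydrolysed with dilute aqueous citric acid to 13. The same chair governs the stereochemistry, but no anion is present to fragment.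

**Step 4.** The likely failures are attack through the substituted (γ) terminus, which gives the branched alcohol and after rearrangement the wrong constitution, and reductive coupling of the allyl chloride. The fallback sets out from 5 and returns at 9, fixing the regiochemistry with a sulfone. Chloride 5 and PhSO2Na in DMF give the allylic sulfone F3. Its α-lithio derivative (n-butyllithium, THF, −78 °C) adds to 6 at the sulfonyl-bearing carbon to give the β-hydroxy sulfone F4. Dess–Martin oxidation gives the β-keto sulfone F5, and SmI2 in THF/MeOH removes the sulfonyl group to give 9.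

**Step 6.** The likely failures are slow reduction of the shielded ketone, which lets uncatalysed background reduction erode the enantiomer ratio, and competing hydroboration of the vinyl group. The fallback sets out from 8 and returns at 10, bypassing 9. It is a Sharpless kinetic resolution of the carbinol epimers with Ti(OiPr)4, D-(−)-diisopropyl tartrate and t-BuOOH over 4 Å sieves at −20 °C. This should consume the (1R) epimer as the epoxy alcohol F6 and leave the (1S) epimer 10. The cost is half of the material and a slow reaction at the tetrasubstituted olefin.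

**Step 10.** The likely failures are proton loss from the ring B allyl cation to dienes, and cleavage of the silyl ether by perrhenic acid followed by transposition of the freed C13 carbinol. The fallback sets out from 15 and returns at 16, replacing the equilibration with a stereospecific walk of oxygen from C8 to C6. Dess–Martin oxidation of 15 gives the enone F7. H2O2/NaOH in MeOH should epoxidise it from the open α face to the 7α,8α-epoxy ketone F8. Wharton transposition (N2H4·H2O, AcOH, MeOH) gives the 6-en-8α-ol F9. Ph3SiOReO3 (cat.) in Et2O at 0 °C then shifts the 8α-oxygen suprafacially to C6α without ionisation, giving 16.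

## Further compounds

F1 | step 7 | trimethylsilyl ether of 10, (1S,3E,7R)-configured | C=C[C@](C)(O[Si](CC)(CC)CC)CC/C=C(\C)C[C@H](O[Si](C)(C)C)C1=C(C)CCCC1(C)C
F2 | step 7 | trimethylsilyl enol ether of 13 (enol ether geometry not specified) | C=C[C@](C)(O[Si](CC)(CC)CC)CC[C@@H](C(C)=C)[C@@]1(C)CCCC(C)(C)C1=CO[Si](C)(C)C
F3 | step 4 | (2E,6R)-2,6-dimethyl-1-(phenylsulfonyl)-6-(triethylsilyloxy)octa-2,7-diene | C=C[C@](C)(O[Si](CC)(CC)CC)CC/C=C(\C)CS(=O)(=O)c1ccccc1
F4 | step 4 | β-hydroxy sulfone, (3E,7R)-3,7-dimethyl-2-(phenylsulfonyl)-7-(triethylsilyloxy)-1-(2,6,6-trimethylcyclohex-1-en-1-yl)nona-3,8-dien-1-ol (C1/C2 diastereomers) | C=C[C@](C)(O[Si](CC)(CC)CC)CC/C=C(\C)C(C(O)C1=C(C)CCCC1(C)C)S(=O)(=O)c1ccccc1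
F5 | step 4 | β-keto sulfone, (3E,7R)-3,7-dimethyl-2-(phenylsulfonyl)-7-(triethylsilyloxy)-1-(2,6,6-trimethylcyclohex-1-en-1-yl)nona-3,8-dien-1-one (C2 epimers) | C=C[C@](C)(O[Si](CC)(CC)CC)CC/C=C(\C)C(C(=O)C1=C(C)CCCC1(C)C)S(=O)(=O)c1ccccc1
F6 | step 6 | epoxy alcohol from the (1R) epimer of 8, (1R,3E,7R)-3,7-dimethyl-7-(triethylsilyloxy)-1-(1,2-epoxy-2,6,6-trimethylcyclohexyl)nona-3,8-dien-1-ol (epoxide configuration left unassigned) | C=C[C@](C)(O[Si](CC)(CC)CC)CC/C=C(\C)C[C@@H](O)C12OC1(C)CCCC2(C)C
F7 | step 10 | (13R)-13-(triethylsilyloxy)labda-7,14-dien-6-one | C=C[C@](C)(O[Si](CC)(CC)CC)CC[C@H]1C(C)=CC(=O)[C@H]2C(C)(C)CCC[C@]12C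
F8 | step 10 | (13R)-7α,8α-epoxy-13-(triethylsilyloxy)labd-14-en-6-one | C=C[C@](C)(O[Si](CC)(CC)CC)CC[C@H]1[C@]3(C)O[C@@H]3C(=O)[C@H]2C(C)(C)CCC[C@]12C
F9 | step 10 | (13R)-13-(triethylsilyloxy)labda-6,14-dien-8α-ol (8β-CH3) | C=C[C@](C)(O[Si](CC)(CC)CC)CC[C@H]1[C@](C)(O)C=C[C@H]2C(C)(C)CCC[C@]12C
A1 | alternative 1 | sclareol, (13R)-labd-14-ene-8α,13-diol | C=C[C@](C)(O)CC[C@H]1[C@](C)(O)CC[C@H]2C(C)(C)CCC[C@]12C
A2 | alternative 1 | (13R)-labda-7,14-dien-13-ol | C=C[C@](C)(O)CC[C@H]1C(C)=CC[C@H]2C(C)(C)CCC[C@]12C
A3 | alternative 1 | (13R)-13-hydroxylabda-7,14-dien-6-one | C=C[C@](C)(O)CC[C@H]1C(C)=CC(=O)[C@H]2C(C)(C)CCC[C@]12C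
A4 | alternative 1 | (6R,13R)-labda-7,14-diene-6,13-diol (6β-OH) | C=C[C@](C)(O)CC[C@H]1C(C)=C[C@@H](O)[C@H]2C(C)(C)CCC[C@]12C
A5 | alternative 2 | (3R,6E,10E)-geranyllinalool, (3R,6E,10E)-3,7,11,15-tetramethylhexadeca-1,6,10,14-tetraen-3-ol | C=C[C@](C)(O)CC/C=C(\C)CC/C=C(\C)CCC=C(C)C
A6 | alternative 2 | (13R)-8α,13-epoxylabd-14-ene (cyclic ether from capture of the C8 cation) | C=C[C@@]1(C)CC[C@H]2[C@](C)(O1)CC[C@H]1C(C)(C)CCC[C@]21C
A7 | alternative 3 | potassium 2-oxidotriene from 9 (1E,3E) | C=C[C@](C)(O[Si](CC)(CC)CC)CC/C=C(\C)/C=C(/[O-])C1=C(C)CCCC1(C)C.[K+]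
A8 | alternative 3 | (13R)-13-(triethylsilyloxy)-9-epi-labda-7,14-dien-6-one (one ring antipode shown; both would form) | C=C[C@](C)(O[Si](CC)(CC)CC)CC[C@@H]1C(C)=CC(=O)[C@H]2C(C)(C)CCC[C@]12C
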